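Remark on the chemistry: the atom numbers C1 (fully substituted oxirane carbon), C2 (acetoxy carbon), C3 (benzoyloxy carbon), C4=C5, C6 (oxirane CH) and C7 (exocyclic CH2) are used for every intermediate; compound 4 is used as paraformaldehyde.

## Analysis of the target

The target is a 7-oxabicyclo[4.1.0]hept-4-ene: a cyclohexene ring C1–C6 whose C1–C6 bond is bridged by an oxirane oxygen, with the C4=C5 double bond attached directly to the oxirane carbon C6 (a vinyl oxirane). C1 is a fully substituted oxirane carbon carrying the benzoyloxymethyl group C7; C2 bears an acetate and the allylic carbon C3 a benzoate. The four stereocentres are contiguous, (1S,2S,3R,6S). The oxirane oxygen and the C3 benzoate lie on one face of the ring, the C2 acetate and C7 on the other, so the C2 and C3 esters are trans and the C2 oxygen is anti to the oxirane. The vinyl oxirane is sensitive to acid, to SN2' attack and to low-valent metals, the C3 ester is allylic, and the three esters can migrate between neighbouring oxygens (C2/C3 vicinal, C2/C7 in a 1,3 relation). The synthesis is hard because a quaternary stereocentre sits inside the oxirane, one acetate must be placed between two benzoates, and the carbocycle has to be closed without elimination towards an arene. The strategy rests on C3: it is an allylic carbinol carbon between the C2 acetate and the cis C4=C5 alkene, so the C3–C4 bond can be made from a C3 aldehyde and a (Z)-alkenyl metal at C4, two chain ends that the cis-oxirane holds on the same side.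

## Retrosynthetic reasoning

Target 23 carries the same acyl group on O3 and O7. Both benzoates are therefore cut in one operation, back to diol 22, and 22 is traced to silyl ether 21 by desilylation. The acetate at C2 is already in place in 21, so no selective acylation among three hydroxyls is ever needed.

In 21 the C3–C4 bond is cut (Nozaki–Hiyama–Kishi transform), giving the open-chain (Z)-iodoalkenyl aldehyde 20. This bond is chosen because it is the only ring bond flanked by a carbinol and an alkene. Cutting it removes the ring and the C3 stereocentre at once and leaves a precursor in which C2 and C5 are fixed cis on the oxirane, so the forward closure is a six-membered ring formation between pre-organised ends. The forward reaction must be non-basic, since 20 is an α-acetoxy aldehyde with a β,γ-oxirane, and it must set C3 trans to C2.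

The aldehyde of 20 is traced to the terminal alkene of allylic acetate 18 (oxidative cleavage), and 18 to allylic alcohol 17. The C2–C3 bond of 17 is cut to oxirane aldehyde 15 and Grignard reagent 16. A vinyl group is preferred to a formyl anion equivalent for two reasons. It is introduced by a magnesium reagent that can chelate the oxirane oxygen and so control C2. It is also unmasked under neutral conditions that a vinyl oxirane and a (Z)-iodoalkene tolerate, whereas a strongly basic carbanion next to the iodoalkene would invite dehydroiodination.

Aldehyde 15 comes from primary alcohol 14 by oxidation. 14 comes from PMB ether 13 by oxidative deprotection, and 13 from epoxy alcohol 12 by silylation. This exchange is unavoidable: the C7 hydroxyl must be free to direct the epoxidation, and C2 can only become a carbonyl once the C1=C6 alkene has been converted to the oxirane.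

The oxirane of 12 is cut back to dienol 11 (Sharpless asymmetric epoxidation). This sets C1 and C6 in one step under reagent control, on a 2,3-disubstituted allylic alcohol with the 3-substituent trans to the hydroxymethyl group.

Dienol 11 is the reduction product of dienoate 10. The C1=C6 bond of 10 is cut (Horner–Wadsworth–Emmons) into (Z)-enal 8, formed in the flask from iodoacrylate 2, and phosphonate carbanion 9, formed from vinylphosphonate 6 and alcohol 7. The E-selective olefination puts the ester (future C7) trans and the alkoxymethyl arm (future C2) cis to C5, which is exactly the relation that the ring closure later requires.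

Iodoacrylate 2 is the hydroiodination product of ethyl propiolate 1, and 6 is the methylenation product of triethyl phosphonoacetate 3 with formaldehyde 4.

## Alternatives that were turned down

Alternative 1: The C1–C6 and C2–C3 bonds would be cut, leading back to furan A1 and maleic anhydride A2. In the forward direction their Diels–Alder reaction gives the exo, meso oxanorbornene anhydride A3; an enantioselective opening of the anhydride would then fix the absolute configuration, and the bridging oxygen would be kept as the C3 oxygen. In its favour, one step from two bulk chemicals forms the carbocycle, all six ring carbons and C7, and the meso adduct is well suited to desymmetrisation; on cost, scale and brevity of ring construction it is clearly stronger than the chosen route. Against it for this target: the carbonyl on C2 is one carbon too many and must be degraded to an oxygen. In the exo adduct that substituent is cis to the C3–O bond, whereas the target needs trans. C1 is a CH that must become a fully oxygenated quaternary centre. The C6–O bond of the bridge must be broken and C1/C6 re-oxidised to the oxirane from a defined face. Throughout, the oxanorbornene can undergo cycloreversion. The chosen strategy closes the ring with every carbon already at its final oxidation level and with C1, C2 and C6 already set.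

Alternative 2: The C1–C6 bond would be cut. In the forward direction the silyl ketene acetal of a sugar-derived six-membered lactone, carrying an (E)-2-chlorovinyl group on the ring-oxygen carbon C4, undergoes an Ireland–Claisen rearrangement through a ring-enforced boat transition state. The C1–C6 bond forms as the C4–O bond breaks, the alkene moves to C4=C5, and the carbocyclic acid A4 results. In its favour, C2 and C3 come from the chiral pool without any selectivity question, and the quaternary centre C1 and the ring arise in one pericyclic step with predictable chirality transfer; on these two points it is stronger than the chosen route. Against it: the lactone needs a long protecting-group sequence. Enolisation next to a β-alkoxy group risks β-elimination. After the rearrangement the acid must still be reduced to C7, the oxirane must be closed by displacement of an allylic chloride at C6, and two identical 4-methoxybenzyl ethers at C2 and C3 must be replaced by two different esters, which the intermediate gives no handle for. The chosen strategy is much shorter and differentiates O2 from O3 by construction, because the acetate is in place while C3 is still a carbonyl.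

Alternative 3: The C1–C6 bond and the C6–O bond would be cut together. In the forward direction base converts a (Z)-allylic cyclic sulfonium salt bearing the C1 ketone into its ylide; the ylide carbon C6 adds to the ketone to close the six-membered ring, and the alkoxide then displaces the sulfide to close the oxirane, giving A5. In its favour, ring, oxirane and both C1 and C6 are created in one step from an acyclic precursor whose C2/C3 diol can come from the chiral pool and whose C7 benzoate is already present; in bonds formed per step it is stronger than the chosen route. Against it: the facial sense of the ylide addition relative to C2 is left to the substrate alone. The basic conditions act on a ketone that has an α-stereocentre at C2, a β-alkoxy group at C3 and an α-acyloxy arm at C7 (epimerisation, elimination, acyl shift). The product again carries two identical ethers at C2 and C3 that must become an acetate and a benzoate. The chosen strategy sets C1 and C6 by reagent control, closes the ring without base, and has the ester pattern settled before the ring exists.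

Key step: step 12

## Route

Step 1
Reactants: 1 ethyl propiolate
Product: 2 ethyl (Z)-3-iodoprop-2-enoate
Conditions: NaI, AcOH, 70 °C
Reagents that add atoms: sodium iodide, [Na+].[I-]
Why: Conjugate hydroiodination of an ynoate; iodide adds to the β-carbon and the allenolate is protonated anti to iodine, so the Z-iodoacrylate should form under kinetic control.

Step 2
Reactants: 3 triethyl phosphonoacetate; 4 formaldehyde (as paraformaldehyde)
Product: 6 ethyl 2-(diethoxyphosphoryl)prop-2-enoate, via hydroxymethyl adduct 5 (not isolated)
Conditions: (CH2O)n, piperidine (cat.), MeOH, reflux; then TsOH (cat.), toluene, reflux with removal of water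
Reagents that add atoms: none
Why: Knoevenagel-type hydroxymethylation of the activated methylene followed by acid-catalysed dehydration, the standard preparation of this vinylphosphonate; the new CH2 is the future C2.

Step 3
Reactants: 2 ethyl (Z)-3-iodoprop-2-enoate; 6 ethyl 2-(diethoxyphosphoryl)prop-2-enoate; 7 4-methoxybenzyl alcohol
Product: 10 ethyl (2E,4Z)-5-iodo-2-{[(4-methoxyphenyl)methoxy]methyl}penta-2,4-dienoate, via (Z)-3-iodoprop-2-enal 8 (not isolated), via phosphonate carbanion 9 (not isolated)
Conditions: 2: iBu2AlH (1.05 equiv), CH2Cl2, −78 °C; separately 7: NaH, THF, 0 °C, then 6; carbanion solution added at −78 °C, then to 0 °C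
Reagents that add atoms: none
Why: One-pot ester reduction and tandem oxa-Michael/Horner–Wadsworth–Emmons olefination; the aluminium hemiacetal releases the labile Z-enal 8 only as it is consumed, the alkoxide of 7 adds to 6 to give the stabilised carbanion 9, and the reversible addition and elimination of 9 should place the ester trans to the iodovinyl group (2E), so the alkoxymethyl arm (future C2) ends up cis to C5.

Step 4
Reactants: 10 ethyl (2E,4Z)-5-iodo-2-{[(4-methoxyphenyl)methoxy]methyl}penta-2,4-dienoate
Product: 11 (2Z,4Z)-5-iodo-2-{[(4-methoxyphenyl)methoxy]methyl}penta-2,4-dien-1-ol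
Conditions: iBu2AlH (2.2 equiv), CH2Cl2, −78 °C
Reagents that add atoms: none
Why: 1,2-Reduction of a conjugated ester to the allylic alcohol; the vinyl iodide, the PMB ether and both alkene geometries are inert to iBu2AlH at this temperature (the 2Z descriptor only reflects the changed priorities, the geometry is unchanged).

Step 5
Reactants: 11 (2Z,4Z)-5-iodo-2-{[(4-methoxyphenyl)methoxy]methyl}penta-2,4-dien-1-ol
Product: 12 [(2R,3S)-3-[(Z)-2-iodoethenyl]-2-{[(4-methoxyphenyl)methoxy]methyl}oxiran-2-yl]methanol
Conditions: Ti(OiPr)4 (10 mol%), L-(+)-diisopropyl tartrate (12 mol%), t-BuOOH (anhydrous, 2 equiv), 4 Å molecular sieves, CH2Cl2, −20 °C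
Reagents that add atoms: tert-butyl hydroperoxide, CC(C)(C)OO
Why: Katsuki–Sharpless asymmetric epoxidation of a 2,3-disubstituted allylic alcohol whose 3-substituent is trans to the hydroxymethyl group, a favourable substrate class; only the alkene flanking the free hydroxyl reacts (the iodoalkene is electron-poor and not allylic to it), and the L-(+)-tartrate delivers oxygen in the sense that turns (E)-2-alken-1-ols into (2S,3S)-epoxy alcohols, which sets C6 as S and, the addition being syn, C1 with it.

Step 6
Reactants: 12 [(2R,3S)-3-[(Z)-2-iodoethenyl]-2-{[(4-methoxyphenyl)methoxy]methyl}oxiran-2-yl]methanol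
Product: 13 tert-butyl{[(2S,3S)-3-[(Z)-2-iodoethenyl]-2-{[(4-methoxyphenyl)methoxy]methyl}oxiran-2-yl]methoxy}dimethylsilane
Conditions: TBSCl, imidazole, DMF, 0 °C to rt
Reagents that add atoms: tert-butyldimethylsilyl chloride, CC(C)(C)[Si](C)(C)Cl
Why: Standard silylation of a primary alcohol; the silyl ether on O7 survives all steps up to the ring closure and, as a poor donor, does not compete for magnesium in step 9.

Step 7
Reactants: 13 tert-butyl{[(2S,3S)-3-[(Z)-2-iodoethenyl]-2-{[(4-methoxyphenyl)methoxy]methyl}oxiran-2-yl]methoxy}dimethylsilane
Product: 14 [(2S,3S)-2-({[tert-butyl(dimethyl)silyl]oxy}methyl)-3-[(Z)-2-iodoethenyl]oxiran-2-yl]methanol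
Conditions: DDQ, CH2Cl2/pH 7 buffer (10:1), 0 °C
Reagents that add atoms: none
Why: Oxidative cleavage of the 4-methoxybenzyl ether (electron transfer from the electron-rich arene, hydrolysis of the oxocarbenium ion); the buffer keeps the vinyl oxirane away from acid, and the silyl ether and vinyl iodide are not oxidised.

Step 8
Reactants: 14 [(2S,3S)-2-({[tert-butyl(dimethyl)silyl]oxy}methyl)-3-[(Z)-2-iodoethenyl]oxiran-2-yl]methanol
Product: 15 (2S,3S)-2-({[tert-butyl(dimethyl)silyl]oxy}methyl)-3-[(Z)-2-iodoethenyl]oxirane-2-carbaldehyde
Conditions: Dess–Martin periodinane, NaHCO3, CH2Cl2, 0 °C to rt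
Reagents that add atoms: none
Why: Dess–Martin oxidation of a primary alcohol under buffered, non-basic conditions; the aldehyde has no α-hydrogen and so cannot epimerise or enolise.

Step 9
Reactants: 15 (2S,3S)-2-({[tert-butyl(dimethyl)silyl]oxy}methyl)-3-[(Z)-2-iodoethenyl]oxirane-2-carbaldehyde; 16 vinylmagnesium bromide
Product: 17 (1S)-1-[(2R,3S)-2-({[tert-butyl(dimethyl)silyl]oxy}methyl)-3-[(Z)-2-iodoethenyl]oxiran-2-yl]prop-2-en-1-ol
Conditions: 16 (1.0 M in THF, 1.3 equiv), CH2Cl2, −78 °C; saturated NH4Cl at −78 °C
Reagents that add atoms: none
Why: Chelation-controlled Grignard addition (Cram chelate model): magnesium bridges the aldehyde oxygen and the oxirane oxygen in a five-membered chelate, and the vinyl group should attack anti to the C1–C6 bond, on the face away from C6 and its cis iodovinyl substituent, which gives the (S)-carbinol at C2 with its oxygen anti to the oxirane; at −78 °C the Grignard reagent attacks neither the oxirane nor the vinyl iodide.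

Step 10
Reactants: 17 (1S)-1-[(2R,3S)-2-({[tert-butyl(dimethyl)silyl]oxy}methyl)-3-[(Z)-2-iodoethenyl]oxiran-2-yl]prop-2-en-1-ol
Product: 18 (1S)-1-[(2S,3S)-2-({[tert-butyl(dimethyl)silyl]oxy}methyl)-3-[(Z)-2-iodoethenyl]oxiran-2-yl]prop-2-en-1-yl acetate
Conditions: Ac2O, pyridine, DMAP (cat.), CH2Cl2, 0 °C to rt
Reagents that add atoms: acetic anhydride, CC(=O)OC(C)=O
Why: Standard DMAP-catalysed acylation of a secondary alcohol; it installs the acetate of the target on O2 while no neighbouring hydroxyl is free, so no migration is possible.

Step 11
Reactants: 18 (1S)-1-[(2S,3S)-2-({[tert-butyl(dimethyl)silyl]oxy}methyl)-3-[(Z)-2-iodoethenyl]oxiran-2-yl]prop-2-en-1-yl acetate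
Product: 20 (1R)-1-[(2S,3S)-2-({[tert-butyl(dimethyl)silyl]oxy}methyl)-3-[(Z)-2-iodoethenyl]oxiran-2-yl]-2-oxoethyl acetate, via diol 19 (not isolated)
Conditions: OsO4 (2 mol%), NaIO4 (4 equiv), 2,6-lutidine, 1,4-dioxane/H2O (3:1), rt
Reagents that add atoms: osmium tetroxide, O=[Os](=O)(=O)=O; sodium periodate, [Na+].[O-]I(=O)(=O)=O
Why: Lemieux–Johnson cleavage; OsO4 should dihydroxylate the terminal monosubstituted alkene in preference to the halogen-deactivated cis-iodoalkene, periodate cleaves diol 19 as it forms and re-oxidises osmium, and the lutidine buffer keeps the medium neutral so that the acetate does not migrate and C2 does not epimerise (the R descriptor of C2 in 20 reflects changed priorities only).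

Step 12
Reactants: 20 (1R)-1-[(2S,3S)-2-({[tert-butyl(dimethyl)silyl]oxy}methyl)-3-[(Z)-2-iodoethenyl]oxiran-2-yl]-2-oxoethyl acetate
Product: 21 (1S,2S,3R,6S)-1-({[tert-butyl(dimethyl)silyl]oxy}methyl)-3-hydroxy-7-oxabicyclo[4.1.0]hept-4-en-2-yl acetate
Conditions: CrCl2 (6 equiv), NiCl2 (1 mol%), degassed DMSO, rt, 0.005 M
Reagents that add atoms: none
Why: CrCl2 reduces NiCl2 to zerovalent nickel, which inserts into the C4–I bond; the alkenyl group passes from divalent nickel to trivalent chromium, and the alkenylchromium species adds to the C3 aldehyde to give a chromium alkoxide that is hydrolysed on work-up. The closest known reaction type is the intramolecular Nozaki–Hiyama–Kishi coupling of iodoalkenyl aldehydes to cyclic allylic alcohols. The six-membered ring closes in a 6-exo-trig mode by formation of the C3–C4 bond, and because metalation and addition retain the alkene geometry, the Z-iodoalkene becomes the cis ring alkene C4=C5. The cis-oxirane holds C2 and C5 on the same side, so the two reacting carbons are already close and closure should outrun intermolecular coupling. The new stereocentre C3 is controlled by C2 and C1 through a half-chair transition state in which the C2 acetate is pseudo-equatorial (anti to the forming bond) and the bulky chromium-bound oxygen is also pseudo-equatorial, on the face of the oxirane oxygen and away from the C7 arm that occupies the other face 1,3 to C3; this gives the 2,3-trans (3R) alcohol. The step needs chemoselectivity for the C–I bond and freedom from base: the reagent is not basic, so the α-acetoxy aldehyde keeps its configuration and the acetate, silyl ether and oxirane survive. The nickel loading is kept low so that zerovalent nickel does not ionise the vinyl oxirane of the product.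

Step 13
Reactants: 21 (1S,2S,3R,6S)-1-({[tert-butyl(dimethyl)silyl]oxy}methyl)-3-hydroxy-7-oxabicyclo[4.1.0]hept-4-en-2-yl acetate
Product: 22 (1S,2S,3R,6S)-3-hydroxy-1-(hydroxymethyl)-7-oxabicyclo[4.1.0]hept-4-en-2-yl acetate
Conditions: Bu4NF/AcOH (1:1, 3 equiv), THF, 0 °C to rt
Reagents that add atoms: none
Why: Fluoride-mediated cleavage of the primary silyl ether; buffering with acetic acid keeps the medium non-basic, so the acetate should not migrate to the freed hydroxyls and the vinyl oxirane is not attacked.

Step 14
Reactants: 22 (1S,2S,3R,6S)-3-hydroxy-1-(hydroxymethyl)-7-oxabicyclo[4.1.0]hept-4-en-2-yl acetate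
Product: 23 [(1S,2S,3R,6S)-2-acetoxy-3-(benzoyloxy)-7-oxabicyclo[4.1.0]hept-4-en-1-yl]methyl benzoate
Conditions: BzCl (3 equiv), pyridine, DMAP (cat.), CH2Cl2, 0 °C to rt
Reagents that add atoms: benzoyl chloride, O=C(Cl)c1ccccc1
Why: DMAP-catalysed acylation of the primary C7 and the secondary allylic C3 hydroxyl with the same reagent; since both oxygens carry benzoate in the target, no selectivity is required and no stereocentre is touched.

## Compound list

1 | ethyl propiolate | C#CC(=O)OCC | starting material
2 | ethyl (Z)-3-iodoprop-2-enoate | CCOC(=O)/C=C\I | intermediate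
3 | triethyl phosphonoacetate | CCOC(=O)CP(=O)(OCC)OCC | starting material
4 | formaldehyde (used as paraformaldehyde) | C=O | starting material
5 | ethyl 2-(diethoxyphosphoryl)-3-hydroxypropanoate | CCOC(=O)C(CO)P(=O)(OCC)OCC | intermediate (not isolated)
6 | ethyl 2-(diethoxyphosphoryl)prop-2-enoate | CCOC(=O)C(=C)P(=O)(OCC)OCC | intermediate
7 | 4-methoxybenzyl alcohol | COc1ccc(CO)cc1 | starting material
8 | (Z)-3-iodoprop-2-enal | O=C/C=C\I | intermediate (not isolated)
9 | sodium salt of the carbanion of ethyl 2-(diethoxyphosphoryl)-3-[(4-methoxyphenyl)methoxy]propanoate | CCOC(=O)[C-](COCc1ccc(OC)cc1)P(=O)(OCC)OCC.[Na+] | intermediate (not isolated)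
10 | ethyl (2E,4Z)-5-iodo-2-{[(4-methoxyphenyl)methoxy]methyl}penta-2,4-dienoate | CCOC(=O)/C(COCc1ccc(OC)cc1)=C/C=C\I | intermediate
11 | (2Z,4Z)-5-iodo-2-{[(4-methoxyphenyl)methoxy]methyl}penta-2,4-dien-1-ol | OC/C(COCc1ccc(OC)cc1)=C/C=C\I | intermediate
12 | [(2R,3S)-3-[(Z)-2-iodoethenyl]-2-{[(4-methoxyphenyl)methoxy]methyl}oxiran-2-yl]methanol | COc1ccc(COC[C@@]2(CO)O[C@H]2/C=C\I)cc1 | intermediate
13 | tert-butyl{[(2S,3S)-3-[(Z)-2-iodoethenyl]-2-{[(4-methoxyphenyl)methoxy]methyl}oxiran-2-yl]methoxy}dimethylsilane | COc1ccc(COC[C@@]2(CO[Si](C)(C)C(C)(C)C)O[C@H]2/C=C\I)cc1 | intermediate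
14 | [(2S,3S)-2-({[tert-butyl(dimethyl)silyl]oxy}methyl)-3-[(Z)-2-iodoethenyl]oxiran-2-yl]methanol | OC[C@@]1(CO[Si](C)(C)C(C)(C)C)O[C@H]1/C=C\I | intermediate
15 | (2S,3S)-2-({[tert-butyl(dimethyl)silyl]oxy}methyl)-3-[(Z)-2-iodoethenyl]oxirane-2-carbaldehyde | O=C[C@@]1(CO[Si](C)(C)C(C)(C)C)O[C@H]1/C=C\I | intermediate
16 | vinylmagnesium bromide | C=C[Mg]Br | starting material
17 | (1S)-1-[(2R,3S)-2-({[tert-butyl(dimethyl)silyl]oxy}methyl)-3-[(Z)-2-iodoethenyl]oxiran-2-yl]prop-2-en-1-ol | C=C[C@H](O)[C@@]1(CO[Si](C)(C)C(C)(C)C)O[C@H]1/C=C\I | intermediate
18 | (1S)-1-[(2S,3S)-2-({[tert-butyl(dimethyl)silyl]oxy}methyl)-3-[(Z)-2-iodoethenyl]oxiran-2-yl]prop-2-en-1-yl acetate | C=C[C@H](OC(C)=O)[C@@]1(CO[Si](C)(C)C(C)(C)C)O[C@H]1/C=C\I | intermediate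
19 | (1S)-1-[(2S,3S)-2-({[tert-butyl(dimethyl)silyl]oxy}methyl)-3-[(Z)-2-iodoethenyl]oxiran-2-yl]-2,3-dihydroxypropyl acetate (both epimers at the secondary carbinol) | OCC(O)[C@H](OC(C)=O)[C@@]1(CO[Si](C)(C)C(C)(C)C)O[C@H]1/C=C\I | intermediate (not isolated)
20 | (1R)-1-[(2S,3S)-2-({[tert-butyl(dimethyl)silyl]oxy}methyl)-3-[(Z)-2-iodoethenyl]oxiran-2-yl]-2-oxoethyl acetate | O=C[C@H](OC(C)=O)[C@@]1(CO[Si](C)(C)C(C)(C)C)O[C@H]1/C=C\I | intermediate
21 | (1S,2S,3R,6S)-1-({[tert-butyl(dimethyl)silyl]oxy}methyl)-3-hydroxy-7-oxabicyclo[4.1.0]hept-4-en-2-yl acetate | CC(=O)O[C@H]1[C@H](O)C=C[C@@H]2O[C@@]21CO[Si](C)(C)C(C)(C)C | intermediate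
22 | (1S,2S,3R,6S)-3-hydroxy-1-(hydroxymethyl)-7-oxabicyclo[4.1.0]hept-4-en-2-yl acetate | CC(=O)O[C@H]1[C@H](O)C=C[C@@H]2O[C@@]21CO | intermediate
23 | [(1S,2S,3R,6S)-2-acetoxy-3-(benzoyloxy)-7-oxabicyclo[4.1.0]hept-4-en-1-yl]methyl benzoate | CC(=O)O[C@H]1[C@H](OC(=O)c2ccccc2)C=C[C@@H]2O[C@@]21COC(=O)c1ccccc1 | target

## Step count and least certain steps

Total step count: 14. Longest linear sequence: 13 steps (steps 1 and 3–14 from compound 1; equally steps 2–14 from compound 3).

Step 12 (key step). The most likely failure is poor facial selectivity at C3: an open Felkin–Anh arrangement would put the carbonyl oxygen pseudo-axial and give the 2,3-cis alcohol, so the outcome depends on the ring transition state overriding it. A second hazard is loss of material through ionisation of the vinyl oxirane by zerovalent nickel, or protonation of the alkenylchromium species before it adds. The fallback keeps the same disconnection and sets out from 20. The cyclisation is run as in step 12. If the C3 epimer, (1S,2S,3S,6S)-1-({[tert-butyl(dimethyl)silyl]oxy}methyl)-3-hydroxy-7-oxabicyclo[4.1.0]hept-4-en-2-yl acetate F1, is the main product, it is treated with benzoic acid, PPh3 and diisopropyl azodicarboxylate in toluene at 0 °C (Mitsunobu inversion). This should give (1S,2S,3R,6S)-2-acetoxy-1-({[tert-butyl(dimethyl)silyl]oxy}methyl)-7-oxabicyclo[4.1.0]hept-4-en-3-yl benzoate F2 with the correct C3 configuration. Desilylation with Bu4NF/AcOH gives (1S,2S,3R,6S)-2-acetoxy-1-(hydroxymethyl)-7-oxabicyclo[4.1.0]hept-4-en-3-yl benzoate F3, and benzoyl chloride/pyridine then gives 23, where the fallback rejoins the route.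

Step 9. The most likely failure is erosion of facial selectivity: if THF breaks the magnesium chelate, the aldehyde reacts through a dipole-minimised conformer and the C2 epimer forms; in the same step some dehydroiodination of the (Z)-iodoalkene by the basic reagent is possible. The fallback sets out from 15. The addition is run as in step 9 and the unwanted epimer, (1R)-1-[(2R,3S)-2-({[tert-butyl(dimethyl)silyl]oxy}methyl)-3-[(Z)-2-iodoethenyl]oxiran-2-yl]prop-2-en-1-ol F4, is separated and treated with acetic acid, PPh3 and diisopropyl azodicarboxylate in THF at 0 °C. The Mitsunobu displacement inverts C2 and installs the acetate in one operation, so this material rejoins the route at 18; C2 is then set by substitution instead of by carbonyl facial selectivity.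

Step 11. The most likely failure is incomplete chemoselectivity of the osmylation (attack on the iodoalkene as well) or acetate migration within diol 19 before it is cleaved.

Step 3. The most likely failure is Z-to-E isomerisation of the labile enal 8, or an unfavourable E/Z ratio in the olefination with the α-branched carbanion. The fallback builds the iodoalkene last and sets out from 6 and 7. Carbanion 9 is formed as in step 3 and condensed with anhydrous 2,2-dimethoxyacetaldehyde (THF, 0 °C) to give ethyl (E)-4,4-dimethoxy-2-{[(4-methoxyphenyl)methoxy]methyl}but-2-enoate F5. Mild aqueous acid (HCO2H/H2O, rt) gives ethyl (E)-2-{[(4-methoxyphenyl)methoxy]methyl}-4-oxobut-2-enoate F6. A Stork–Zhao olefination ((Ph3PCH2I)I, NaN(SiMe3)2, THF/DMPU, −78 °C) then installs the (Z)-iodoalkene and rejoins the route at 10.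

## Further compounds

F1 | step 12 | (1S,2S,3S,6S)-1-({[tert-butyl(dimethyl)silyl]oxy}methyl)-3-hydroxy-7-oxabicyclo[4.1.0]hept-4-en-2-yl acetate | CC(=O)O[C@H]1[C@@H](O)C=C[C@@H]2O[C@@]21CO[Si](C)(C)C(C)(C)C
F2 | step 12 | (1S,2S,3R,6S)-2-acetoxy-1-({[tert-butyl(dimethyl)silyl]oxy}methyl)-7-oxabicyclo[4.1.0]hept-4-en-3-yl benzoate | CC(=O)O[C@H]1[C@H](OC(=O)c2ccccc2)C=C[C@@H]2O[C@@]21CO[Si](C)(C)C(C)(C)C
F3 | step 12 | (1S,2S,3R,6S)-2-acetoxy-1-(hydroxymethyl)-7-oxabicyclo[4.1.0]hept-4-en-3-yl benzoate | CC(=O)O[C@H]1[C@H](OC(=O)c2ccccc2)C=C[C@@H]2O[C@@]21CO
F4 | step 9 | (1R)-1-[(2R,3S)-2-({[tert-butyl(dimethyl)silyl]oxy}methyl)-3-[(Z)-2-iodoethenyl]oxiran-2-yl]prop-2-en-1-ol | C=C[C@@H](O)[C@@]1(CO[Si](C)(C)C(C)(C)C)O[C@H]1/C=C\I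
F5 | step 3 | ethyl (E)-4,4-dimethoxy-2-{[(4-methoxyphenyl)methoxy]methyl}but-2-enoate | CCOC(=O)/C(COCc1ccc(OC)cc1)=C/C(OC)OC
F6 | step 3 | ethyl (E)-2-{[(4-methoxyphenyl)methoxy]methyl}-4-oxobut-2-enoate | CCOC(=O)/C(COCc1ccc(OC)cc1)=C/C=O
A1 | alternative 1 | furan | c1ccoc1
A2 | alternative 1 | maleic anhydride | O=C1C=CC(=O)O1
A3 | alternative 1 | exo-7-oxabicyclo[2.2.1]hept-5-ene-2,3-dicarboxylic anhydride (meso) | O=C1OC(=O)[C@H]2[C@@H]1[C@@H]1C=C[C@H]2O1
A4 | alternative 2 | 6-chloro-2,3-bis[(4-methoxyphenyl)methoxy]-1-(triethylsilyloxy)cyclohex-4-ene-1-carboxylic acid | COc1ccc(cc1)CO[C@H]1[C@H](OCc2ccc(OC)cc2)C=C[C@@H](Cl)[C@@]1(O[Si](CC)(CC)CC)C(=O)O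
A5 | alternative 3 | {2,3-bis[(4-methoxyphenyl)methoxy]-7-oxabicyclo[4.1.0]hept-4-en-1-yl}methyl benzoate | COc1ccc(cc1)CO[C@H]1[C@H](OCc2ccc(OC)cc2)C=C[C@@H]2O[C@@]21COC(=O)c1ccccc1
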